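A small charge opened the books: [electrophile] of 0.015 M, with 1.05 equiv of nucleophile, and I kept the ledger in percent of the electrophile charged.

| setting | cedar | alder | south-east | north-east |
|---|---|---|---|---|
| electrophile | 0.015 M | 0.015 M | 0.015 M | 0.015 M |
| nucleophile | 1.05 equiv | 1.05 equiv | 1.05 equiv | 1.05 equiv |
| free base | 0.41 equiv | 0.61 equiv | 0.450 equiv | 0.300 equiv |
| remark | run made earlier | run made earlier |  |  |
| time |  |  | 5.0 h | 5.0 h |

- cedar (time / h: electrophile / %, product / %): 0.667: 67.5, 19.1; 2.00: 35.4, 34.3; 3.00: 25.4, 38.7; 5.00: 14.1, 44.1
- alder (time / h: electrophile / %, product / %): 1.33: 47.4, 28.3; 2.50: 27.9, 36.4; 4.00: 16.6, 42.4; 5.00: 12.7, 44.1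

(standard deviation of a reading: 0.5 percentage points)

- on the list of suspects stand: electrophile <-> dormant form; acid set free + free base <-> salt of the base; nucleophile + acid set free <-> protonated nucleophile; acid set free -> by-product carried off; electrophile + nucleophile -> acid set free + product
- what has gone from electrophile into another species counts as reacted, even if it can come back

- part of the electrophile that has reacted at the end, south-east
- part of the electrophile that has reacted at the end, north-east
- what raising the equivalents of free base from its lowest to its highest value here does to the part of the electrophile that has reacted (changes below 5 percentage points count as none) (no change / it rises / it falls)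

The list of suspects gave electrophile two exits, product and dormant form, so I kept a ledger with three entries. In cedar at 5.00 h, 14.1 % of the charge was still electrophile and 44.1 % was product. I booked the remainder, 41.8 %, as dormant form. Alder closed at 5.00 h with 12.7 % as electrophile, 44.1 % as product and 43.2 % as remainder.

I called dormant form over product the split: 0.948 in cedar and 0.980 in alder. An even split of 1 was the zero of my scale, where the two exits drew level. Both readings lay near that zero. Product read the same in the two runs, though free base went from 0.41 equiv to 0.61 equiv. Reacted electrophile is product times one plus the split, so the mean split gave me 86.6 % for both new flasks. For north-east, at 0.300 equiv, that meant stepping below the runs.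

The forecast gave 86.2 % for south-east, 84 % for north-east and no change for the trend, and it held that “The dormant channel buffers the loss”. Its north-east figure lay below mine.

The flasks gave 87.1 % in south-east and 86.8 % in north-east. The trend was no change, a shift of 0.37 percentage points.

    electrophile ⇌ dormant form (K = 6.86, k = 7.46 × 10⁻⁵ s⁻¹)
    acid set free + free base ⇌ salt of the base, settled at all times (K = 1.00 × 10⁵ M⁻¹)
    nucleophile + acid set free ⇌ protonated nucleophile, settled at all times (K = 2.07 × 10⁵ M⁻¹)
    acid set free → by-product carried off (k = 1.55 × 10⁻⁴ s⁻¹)
    electrophile + nucleophile → acid set free + product (k = 0.00738 M⁻¹ s⁻¹)

In north-east the step to dormant form had 79 % of its turnover behind it by 2.50 h, while nucleophile fell to 38.3 % of its charge. At 5.00 h the forward half-life of electrophile towards dormant form, 2.6 h, was shorter than its half-life towards product, 5.9 h, and the split in north-east stood at 1.02. A neighbour flask, north-east with 0.0060 M of electrophile and equivalents and time held, reached 81.2 % reacted with 27.6 % product, and its split of 1.94 was twice the cedar reading.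

The readings were computed with constants of no real substance.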